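**Strategy**

Everything rests on the furylic carbinol carbon, which bears the ester oxygen, C4 of the furan ring and the CH2 of the 4-methylpent-3-enyl chain. That O–C(furyl)–CH2–alkenyl pattern is what a vinylboron ate complex delivers when an aryl group shifts from boron to carbon while palladium alkenylates the terminal CH2. One conjunctive coupling therefore joins furan-3-yllithium, vinylboronic acid pinacol ester and isobutenyl triflate, forms two C–C bonds and sets the (R) centre as a C–B bond; the precursor is the lithium furyl(vinyl)borate made in the flask. Stereoretentive oxidation, acylation, C5 borylation of the furan, Suzuki coupling and desilylation complete the route.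

Key step: step 2

Assumption: the (Sp,Sp) antipode of the MandyPhos ligand is taken to give the (R) boronate, by analogy with aryl migrations in this coupling. The sense of induction would be checked on the derived carbinol by Mosher ester analysis, and the (Rp,Rp) antipode would be used instead if it proved opposite.

**Route**

Step 1
Reactants: 1 isobutyraldehyde (2-methylpropanal)
Product: 2 2-methylprop-1-en-1-yl trifluoromethanesulfonate
Conditions: Tf2O (1.1 equiv), 2,6-di-tert-butyl-4-methylpyridine (1.2 equiv), CH2Cl2, 0 °C to reflux; pentane, filtration, distillation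
Reagents that add atoms: trifluoromethanesulfonic anhydride, O=S(=O)(OS(=O)(=O)C(F)(F)F)C(F)(F)F
Why: Enol triflate formation from an enolisable aldehyde, in which O-triflation gives an oxocarbenium triflate that the hindered, non-nucleophilic pyridine deprotonates at the α-carbon; because that carbon carries two methyl groups, only one alkene isomer can form.

Step 2
Reactants: 3 3-bromofuran; 4 4,4,5,5-tetramethyl-2-vinyl-1,3,2-dioxaborolane; 2 2-methylprop-1-en-1-yl trifluoromethanesulfonate
Product: 7 (R)-2-[1-(furan-3-yl)-4-methylpent-3-en-1-yl]-4,4,5,5-tetramethyl-1,3,2-dioxaborolane, via furan-3-yllithium 5 (not isolated), via lithium furyl(vinyl)pinacolatoborate 6 (not isolated)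
Conditions: 3 (1.05 equiv), n-BuLi (1.00 equiv), Et2O, −78 °C, 30 min; 4 (1.0 equiv), −78 °C to rt; volatiles removed in vacuo; then Pd(OAc)2 (2 mol%), (Sp,Sp)-MandyPhos (Ar2P groups, Ar = 4-methoxy-3,5-dimethylphenyl; 2.4 mol%), KOTf (1 equiv), 2 (1.2 equiv), THF, 60 °C, 16 h
Reagents that add atoms: none
Why: Bromine–lithium exchange at −78 °C gives 5 before it can isomerise to the 2-lithio isomer, and 5 adds to the vacant boron orbital of 4 to give four-coordinate borate 6. Oxidative addition of 2 to zerovalent palladium gives a cationic alkenyl complex of divalent palladium that binds the vinyl group of 6 and triggers an anti 1,2-shift of the furyl group from boron to the α-carbon while the terminal carbon bonds to palladium; reductive elimination then forms the CH2–CH= bond. The closest known reaction type is the palladium-catalysed enantioselective conjunctive cross-coupling of aryl(vinyl)boron ate complexes with aryl and alkenyl triflates, applied here to a heteroaryl migrating group. No ring closes. The one new stereocentre, the boron-bearing carbon, is controlled by the chiral bisphosphine, which selects the face of the vinyl group that palladium binds while the furyl group arrives anti to the metal. The step needs the metallate shift to beat direct furyl-to-palladium transfer and β-hydride elimination, which the triflate electrophile, the bromide-free borate (n-BuBr and residual 3 stripped, KOTf as scavenger) and the wide-bite-angle ligand should secure; the regiochemistry is built in, since the shift can only place furyl on the boron-bearing carbon and the alkenyl group on the terminal CH2.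

Step 3
Reactants: 7 (R)-2-[1-(furan-3-yl)-4-methylpent-3-en-1-yl]-4,4,5,5-tetramethyl-1,3,2-dioxaborolane
Product: 8 (R)-1-(furan-3-yl)-4-methylpent-3-en-1-ol
Conditions: NaBO3·4H2O (4 equiv), THF/H2O (1:1), rt
Reagents that add atoms: sodium perborate tetrahydrate, [Na+].[O-]OB=O.O.O.O.O
Why: Boronate oxidation, in which the peroxide anion adds to boron and the furylic carbon migrates from boron to oxygen with retention, so the (R) C–B bond becomes the (R) C–O bond, while the mild oxidant should spare the furan and the trisubstituted alkene.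

Step 4
Reactants: 8 (R)-1-(furan-3-yl)-4-methylpent-3-en-1-ol; 9 (R)-2-methylbutanoic acid
Product: 10 (1R)-1-(furan-3-yl)-4-methylpent-3-en-1-yl (2R)-2-methylbutanoate
Conditions: 9 (1.2 equiv), DCC (1.3 equiv), DMAP (0.1 equiv), CH2Cl2, 0 °C to rt
Reagents that add atoms: none
Why: Steglich esterification, in which the acid is activated as the O-acylisourea and the N-acylpyridinium ion and acylates the alcohol oxygen, so the carbinol C–O bond is never broken and its (R) configuration is kept, while low temperature and catalytic DMAP should keep the α-stereocentre of the acyl group from epimerising.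

Step 5
Reactants: 10 (1R)-1-(furan-3-yl)-4-methylpent-3-en-1-yl (2R)-2-methylbutanoate
Product: 11 (1R)-4-methyl-1-[5-(4,4,5,5-tetramethyl-1,3,2-dioxaborolan-2-yl)furan-3-yl]pent-3-en-1-yl (2R)-2-methylbutanoate
Conditions: [Ir(OMe)(cod)]2 (1.5 mol%), 4,4'-di-tert-butyl-2,2'-bipyridine (3 mol%), B2pin2 (1.0 equiv), THF, rt; short silica plug
Reagents that add atoms: bis(pinacolato)diboron, CC1(C)OB(OC1(C)C)B1OC(C)(C)C(C)(C)O1
Why: Iridium-catalysed aromatic C–H borylation, which is sterically controlled and favours furan α-positions, so C5 should react as the only unhindered α C–H (C2 is flanked by the branched side chain), and the ester, the trisubstituted alkene and both stereocentres should be left alone at room temperature.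

Step 6
Reactants: 12 2-bromobenzene-1,4-diol
Product: 13 2-bromo-1,4-bis(tert-butyldimethylsilyloxy)benzene
Conditions: TBSCl (2.4 equiv), imidazole (5 equiv), DMF, rt
Reagents that add atoms: tert-butyldimethylsilyl chloride, CC(C)(C)[Si](C)(C)Cl
Why: Imidazole-promoted O-silylation of both phenols, which masks the acidic, easily oxidised hydroquinone for the cross-coupling and can be undone later with fluoride without touching the ester.

Step 7
Reactants: 11 (1R)-4-methyl-1-[5-(4,4,5,5-tetramethyl-1,3,2-dioxaborolan-2-yl)furan-3-yl]pent-3-en-1-yl (2R)-2-methylbutanoate; 13 2-bromo-1,4-bis(tert-butyldimethylsilyloxy)benzene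
Product: 14 (1R)-1-{5-[2,5-bis(tert-butyldimethylsilyloxy)phenyl]furan-3-yl}-4-methylpent-3-en-1-yl (2R)-2-methylbutanoate
Conditions: 13 (1.1 equiv), Pd(XPhos)(2'-aminobiphenyl-2-yl)Cl (second-generation XPhos palladacycle precatalyst, 3 mol%), 0.5 M aq K3PO4 (2 equiv), THF, degassed, 40 °C
Reagents that add atoms: none
Why: Suzuki–Miyaura coupling, in which a fast-activating biarylphosphine precatalyst should let transmetalation of the furan-2-yl boronate outrun protodeboronation at 40 °C and cope with the ortho-substituted, electron-rich bromide, while aqueous phosphate is mild enough for the ester and its α-stereocentre and any silyl group lost would be removed in step 8 anyway.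

Step 8
Reactants: 14 (1R)-1-{5-[2,5-bis(tert-butyldimethylsilyloxy)phenyl]furan-3-yl}-4-methylpent-3-en-1-yl (2R)-2-methylbutanoate
Product: 15 (1R)-1-[5-(2,5-dihydroxyphenyl)furan-3-yl]-4-methylpent-3-en-1-yl (2R)-2-methylbutanoate (CNP0144658.1)
Conditions: Bu4NF (2.5 equiv), AcOH (3 equiv), THF, 0 °C, argon, degassed solvents; work-up with aq Na2S2O4
Reagents that add atoms: none
Why: Fluoride cleavage of the aryl silyl ethers, driven by the strong Si–F bond, with acetic acid protonating the phenoxides so that the ester is neither cleaved nor epimerised and the hydroquinone is not air-oxidised; no stereocentre is involved.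

**Compound list**

1 | isobutyraldehyde | CC(C)C=O | starting material
2 | 2-methylprop-1-en-1-yl trifluoromethanesulfonate | CC(C)=COS(=O)(=O)C(F)(F)F | intermediate
3 | 3-bromofuran | Brc1ccoc1 | starting material
4 | 4,4,5,5-tetramethyl-2-vinyl-1,3,2-dioxaborolane | C=CB1OC(C)(C)C(C)(C)O1 | starting material
5 | furan-3-yllithium | [Li]c1ccoc1 | intermediate
6 | lithium (furan-3-yl)(vinyl)(pinacolato)borate | [Li+].C=C[B-]1(c2ccoc2)OC(C)(C)C(C)(C)O1 | intermediate
7 | (R)-2-[1-(furan-3-yl)-4-methylpent-3-en-1-yl]-4,4,5,5-tetramethyl-1,3,2-dioxaborolane | CC1(C)OB([C@H](CC=C(C)C)c2ccoc2)OC1(C)C | intermediate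
8 | (R)-1-(furan-3-yl)-4-methylpent-3-en-1-ol | O[C@H](CC=C(C)C)c1ccoc1 | intermediate
9 | (R)-2-methylbutanoic acid | CC[C@@H](C)C(=O)O | starting material
10 | (1R)-1-(furan-3-yl)-4-methylpent-3-en-1-yl (2R)-2-methylbutanoate | CC[C@@H](C)C(=O)O[C@H](CC=C(C)C)c1ccoc1 | intermediate
11 | (1R)-4-methyl-1-[5-(4,4,5,5-tetramethyl-1,3,2-dioxaborolan-2-yl)furan-3-yl]pent-3-en-1-yl (2R)-2-methylbutanoate | CC[C@@H](C)C(=O)O[C@H](CC=C(C)C)c1coc(B2OC(C)(C)C(C)(C)O2)c1 | intermediate
12 | 2-bromobenzene-1,4-diol | Oc1ccc(O)c(Br)c1 | starting material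
13 | 2-bromo-1,4-bis(tert-butyldimethylsilyloxy)benzene | CC(C)(C)[Si](C)(C)Oc1ccc(O[Si](C)(C)C(C)(C)C)c(Br)c1 | intermediate
14 | (1R)-1-{5-[2,5-bis(tert-butyldimethylsilyloxy)phenyl]furan-3-yl}-4-methylpent-3-en-1-yl (2R)-2-methylbutanoate | CC[C@@H](C)C(=O)O[C@H](CC=C(C)C)c1coc(-c2cc(O[Si](C)(C)C(C)(C)C)ccc2O[Si](C)(C)C(C)(C)C)c1 | intermediate
15 | (1R)-1-[5-(2,5-dihydroxyphenyl)furan-3-yl]-4-methylpent-3-en-1-yl (2R)-2-methylbutanoate | CC[C@@H](C)C(=O)O[C@H](CC=C(C)C)c1coc(-c2cc(O)ccc2O)c1 | target

**Step count**

Total steps: 8. Longest linear sequence: 7 steps (1 → 2 → 7 → 8 → 10 → 11 → 14 → 15, steps 1, 2, 3, 4, 5, 7 and 8); step 6 is a one-step side branch.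

**Steps most likely to fail**

Step 2. The furyl or vinyl group may pass from boron straight to palladium (plain cross-coupling) instead of undergoing the 1,2-shift, facial discrimination may be poor with a heteroaryl migrating group, or 5 may drift to the 2-lithio isomer before it is trapped. Within the same approach, the neopentyl glycol ester of vinylboronic acid would be tried first. The fallback sets out from 5 and comes back at 8, and reaches the carbinol without any boron shift. Compound 5, made as in step 2, would be quenched with DMF to give furan-3-carbaldehyde F1, which can also be bought. Brown allylation with the B-allyldiisopinocampheylborane antipode prepared from (−)-α-pinene (Et2O, −78 °C, then NaOH/H2O2) is expected, by analogy with benzaldehyde, to give (R)-1-(furan-3-yl)but-3-en-1-ol F2. Cross-metathesis of F2 with excess 2-methylbut-2-ene and the second-generation Grubbs catalyst RuCl2(H2IMes)(PCy3)(=CHPh) (CH2Cl2, 40 °C) would exchange the terminal CH2 for the isopropylidene group and give 8.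

Step 7. Protodeboronation of the electron-rich furan-2-yl boronate may outrun transmetalation, oxidative addition of the hindered electron-rich bromide may be slow, and silyl groups may be lost early, exposing an oxidisable hydroquinone to base. The fallback sets out from 11 and comes back at 14, carrying the boron in a slow-release form. Treatment of 11 with KHF2 (MeOH/H2O, rt) should give potassium trifluoro{4-[(1R)-4-methyl-1-{[(2R)-2-methylbutanoyl]oxy}pent-3-en-1-yl]furan-2-yl}borate F3. This salt would be coupled with 13 under trifluoroborate conditions (Pd(OAc)2, RuPhos, K2CO3, toluene/H2O, 80 °C), where the boronic acid is released only as fast as it is consumed, to give 14.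

Step 5. Borylation may spread to C2 or go twice, or the pinacolborane formed may hydroborate or isomerise the trisubstituted alkene. The fallback sets out from 13 and comes back at 14, bringing the aryl group in before the key step so that no C–H borylation is needed.
- Miyaura borylation of 13 (Pd(dppf)Cl2, B2pin2, KOAc, dioxane, 80 °C) would give 2-[2,5-bis(tert-butyldimethylsilyloxy)phenyl]-4,4,5,5-tetramethyl-1,3,2-dioxaborolane F4.
- Suzuki–Miyaura coupling of F4 with commercial 2,4-dibromofuran at its more reactive C2–Br bond (Pd(PPh3)4, aq K3PO4, THF, 50 °C) would give 4-bromo-2-[2,5-bis(tert-butyldimethylsilyloxy)phenyl]furan F5.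
- Bromine–lithium exchange (n-BuLi, Et2O, −78 °C) would give {5-[2,5-bis(tert-butyldimethylsilyloxy)phenyl]furan-3-yl}lithium F6, which with 4 forms lithium {5-[2,5-bis(tert-butyldimethylsilyloxy)phenyl]furan-3-yl}(vinyl)(pinacolato)borate F7.
- Conjunctive coupling of F7 with 2 under the conditions of step 2 would give (R)-2-(1-{5-[2,5-bis(tert-butyldimethylsilyloxy)phenyl]furan-3-yl}-4-methylpent-3-en-1-yl)-4,4,5,5-tetramethyl-1,3,2-dioxaborolane F8.
- Oxidation as in step 3 would give (R)-1-{5-[2,5-bis(tert-butyldimethylsilyloxy)phenyl]furan-3-yl}-4-methylpent-3-en-1-ol F9, and Steglich esterification of F9 with 9 as in step 4 would give 14.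

**Further compounds**

F1 | step 2 | furan-3-carbaldehyde | O=Cc1ccoc1
F2 | step 2 | (R)-1-(furan-3-yl)but-3-en-1-ol | O[C@H](CC=C)c1ccoc1
F3 | step 7 | potassium trifluoro{4-[(1R)-4-methyl-1-{[(2R)-2-methylbutanoyl]oxy}pent-3-en-1-yl]furan-2-yl}borate | [K+].CC[C@@H](C)C(=O)O[C@H](CC=C(C)C)c1coc([B-](F)(F)F)c1
F4 | step 5 | 2-[2,5-bis(tert-butyldimethylsilyloxy)phenyl]-4,4,5,5-tetramethyl-1,3,2-dioxaborolane | CC(C)(C)[Si](C)(C)Oc1ccc(O[Si](C)(C)C(C)(C)C)c(B2OC(C)(C)C(C)(C)O2)c1
F5 | step 5 | 4-bromo-2-[2,5-bis(tert-butyldimethylsilyloxy)phenyl]furan | Brc1coc(-c2cc(O[Si](C)(C)C(C)(C)C)ccc2O[Si](C)(C)C(C)(C)C)c1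
F6 | step 5 | {5-[2,5-bis(tert-butyldimethylsilyloxy)phenyl]furan-3-yl}lithium | [Li]c1coc(-c2cc(O[Si](C)(C)C(C)(C)C)ccc2O[Si](C)(C)C(C)(C)C)c1
F7 | step 5 | lithium {5-[2,5-bis(tert-butyldimethylsilyloxy)phenyl]furan-3-yl}(vinyl)(pinacolato)borate | [Li+].C=C[B-]1(c2coc(-c3cc(O[Si](C)(C)C(C)(C)C)ccc3O[Si](C)(C)C(C)(C)C)c2)OC(C)(C)C(C)(C)O1
F8 | step 5 | (R)-2-(1-{5-[2,5-bis(tert-butyldimethylsilyloxy)phenyl]furan-3-yl}-4-methylpent-3-en-1-yl)-4,4,5,5-tetramethyl-1,3,2-dioxaborolane | CC1(C)OB([C@H](CC=C(C)C)c2coc(-c3cc(O[Si](C)(C)C(C)(C)C)ccc3O[Si](C)(C)C(C)(C)C)c2)OC1(C)C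
F9 | step 5 | (R)-1-{5-[2,5-bis(tert-butyldimethylsilyloxy)phenyl]furan-3-yl}-4-methylpent-3-en-1-ol | O[C@H](CC=C(C)C)c1coc(-c2cc(O[Si](C)(C)C(C)(C)C)ccc2O[Si](C)(C)C(C)(C)C)c1
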